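The data are simulated from invented constants; scatter was added.

A minute is a poor unit across flasks held at 35 °C and 10 °C, so each flask's time is counted here in a unit of its own.

| setting | cedar | oak | north-east | north |
|---|---|---|---|---|
| starting material | 0.54 M | 1.2 M | 0.80 M | 0.80 M |
| gas | 79 mM (held) | 79 mM (held) | 79 mM (held) | 79 mM (held) |
| temperature | 16 °C | 30 °C | 35 °C | 10 °C |
| remark | run made earlier | run made earlier |  |  |
| time |  |  | 25 min | 25 min |

| cedar: time / min | cedar: target / % | oak: time / min | oak: target / % |
|---|---|---|---|
| 3.00 | 1.5 | 1.33 | 3.3 |
| 5.00 | 8.5 | 2.00 | 5.3 |
| 8.00 | 7.2 | 3.00 | 6.2 |
| 12.0 | 9.6 | 5.00 | 8.2 |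
| 25.0 | 11.0 | 10.0 | 10.5 |
| 40.0 | 9.1 | 15.0 | 12.8 |

(scatter of a reading: 1 percentage point)

- at the start none of the gas is in solution

1. which flask leads in amount of target, in percent of the starting material charged ("all alike" within 1.5 percentage points) (north-east / north / all alike)
2. how much target is there at the end, in percent of the starting material charged: north-east
3. how much target is there at the end, in percent of the starting material charged: north

That unit is the top time, when target stops rising and starts to fall. Cedar read highest at 11.0% after 25.0 min, then 9.1% after 40.0 min, a weak sign against a scatter of 1 percentage point. The reckoning here accepts that top and assumes, as a rule of thumb, that rates double every 10 K. The top time then comes to 6.70 min for north-east and 37.9 min for north. The age number, asked time over top time, is 3.73 for north-east and 0.660 for north. Above 1 a flask counts as past its top, below 1 as still climbing, so north-east should be falling, north rising, and north should lead.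

Oak tests this. Its number at the last reading is 1.58, yet it read 10.5% and then 12.8%. So oak goes against the number as read, though that rise of 2.3 points lies between two readings, each with a scatter of 1 point. The number also holds no charge, and oak's 1.2 M and the 0.80 M of the asked flasks both differ from cedar's 0.54 M. One number was therefore not enough: it gives no percentages, and its direction stays a tentative call.

The forecast differs: cedar “looks like an equilibrium or stall”, with north-east leading at 14% and north at 9%.

The flasks give 5.66% in north-east and 13.8% in north, so north leads.

    gas ⇌ coupling partner, rate k1*(csat - [coupling partner]) (kL = 1.40 min⁻¹)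
    starting material + coupling partner → target, rate k2*[starting material]^1.5*[coupling partner] (k = 0.830 M⁻¹·⁵ min⁻¹, Ea = 42.0 kJ mol⁻¹)
    coupling partner + target → over-reaction product (k = 4.70 M⁻¹ min⁻¹, Ea = 56.0 kJ mol⁻¹)
    (constants at 35 °C)

North-east fell from 9.61% at 12.5 min, and north rose from 9.96%, the directions the age number gave. Neither flask is at rest at the asked time. After 250 min, ten times as long, north-east holds 0.0331% target and 98.4% over-reaction product. After 250 min, north holds 1.66% target and 83.9% over-reaction product.

North left until 90.0 min has an age number of 2.38, past its top, so its target should stand below 13.8%. It stands at 8.84%, beside 50.2% over-reaction product.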